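**Retrosynthetic overview**

1. Target 21, (2S)-5-hydroxy-2-(3-hydroxy-4-methoxyphenyl)-7-methoxy-8-prenylchroman-4-one, comes from its ring B methoxymethyl ether 20 by acetal cleavage in the last step.
2. Structural basis: ring A meets ring C only through the C4a–C8a bond, and C5, C6, C7, C8 carry OH, H, OMe and prenyl, the 1,3-dioxygenation of a γ-prenylated acetoacetate chain. Ring A is therefore cut at C4a–C5 and C8a–C8.
3. 20 comes from vinylketene acetal 16 (C5 to C8) and sulfinyl dihydropyranone 8 (C4a=C8a) by [4+2] cycloaddition, then loss of PhSOH and MeOH to reach the arene.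
4. 8 comes from sulfide 7, from (S)-dihydropyranone 5, from aldehyde 2 and siloxy diene 3 (asymmetric hetero-Diels–Alder sets C2 and ring C). 16 comes from enoate 14, from keto ester 12, from methyl acetoacetate 9 and prenyl bromide 10.
5. Ring order: ring B (bought, from isovanillin 1), ring C (step 2), ring A (step 8).

Key step: step 8

Assumption: (S)-BINOL is taken as the ligand antipode that sends diene 3 to the Si face of aldehyde 2 (the sense that gives 2S), by analogy with the facial preference of titanium BINOLates toward aryl aldehydes; if the sense is reversed with this aldehyde, (R)-BINOL is used and nothing else changes.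

Remark: compounds 6, 8, 17 and 18 carry transient stereocentres (C5/C6 of 6, sulfur, C4a/C5/C8/C8a) that should form as mixtures and are all destroyed by the end of step 8; only C2 is defined in their SMILES.

**Route**

Step 1
Reactants: 1 isovanillin (3-hydroxy-4-methoxybenzaldehyde)
Product: 2 4-methoxy-3-(methoxymethoxy)benzaldehyde
Conditions: MOMCl, iPr2NEt, CH2Cl2, 0 °C → rt
Reagents that add atoms: chloromethyl methyl ether, COCCl
Why: Williamson-type O-alkylation of the phenol with the reactive chloromethyl ether should be clean, since the aldehyde is inert to the amine base and the acetal survives every later non-acidic step.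

Step 2
Reactants: 2 4-methoxy-3-(methoxymethoxy)benzaldehyde; 3 (E)-1-methoxy-3-(trimethylsilyloxy)buta-1,3-diene
Product: 5 (S)-2-[4-methoxy-3-(methoxymethoxy)phenyl]-2,3-dihydro-4H-pyran-4-one, via silylated aldol adduct 4 (not isolated)
Conditions: (S)-BINOL (20 mol %), Ti(OiPr)4 (10 mol %), 4 Å MS, Et2O, −20 °C; then CF3CO2H (cat.), CH2Cl2, 0 °C
Reagents that add atoms: none
Why: In this catalytic asymmetric hetero-Diels–Alder reaction of the Mukaiyama aldol type the chiral titanium BINOLate should bind the aldehyde and expose its Si face to the diene terminus, which sets C2 as S, and brief catalytic acid then closes ring C by oxa-Michael addition and loss of methanol without cleaving the aryl methoxymethyl ether.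

Step 3
Reactants: 5 (S)-2-[4-methoxy-3-(methoxymethoxy)phenyl]-2,3-dihydro-4H-pyran-4-one
Product: 7 (S)-2-[4-methoxy-3-(methoxymethoxy)phenyl]-5-(phenylsulfanyl)-2,3-dihydro-4H-pyran-4-one, via chloro sulfide adduct 6 (not isolated)
Conditions: PhSH, NCS, CH2Cl2, 0 °C (forms PhSCl); add to 5, CH2Cl2, −78 °C; then Et3N, −78 → 0 °C
Reagents that add atoms: benzenesulfenyl chloride, ClSc1ccccc1 (made in the flask from thiophenol, Sc1ccccc1, and N-chlorosuccinimide)
Why: Electrophilic α-sulfenylation of an enol ether by addition–elimination should put sulfur on the nucleophilic C5 of the vinylogous ester (chloride at C6), and triethylamine then removes HCl to restore conjugation while being too weak to enolise C3 and endanger C2.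

Step 4
Reactants: 7 (S)-2-[4-methoxy-3-(methoxymethoxy)phenyl]-5-(phenylsulfanyl)-2,3-dihydro-4H-pyran-4-one
Product: 8 (2S)-2-[4-methoxy-3-(methoxymethoxy)phenyl]-5-(phenylsulfinyl)-2,3-dihydro-4H-pyran-4-one (both sulfur epimers)
Conditions: mCPBA (1.0 equiv), CH2Cl2, −78 → −30 °C
Reagents that add atoms: 3-chloroperoxybenzoic acid, O=C(OO)c1cccc(Cl)c1
Why: Chemoselective sulfide-to-sulfoxide oxidation should stop at the sulfoxide with one equivalent of peracid at low temperature, because the sulfide is far more nucleophilic than the carbonyl-deactivated enol ether or the arene, and the sulfur configuration does not matter since sulfur is lost in step 8.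

Step 5
Reactants: 9 methyl acetoacetate; 10 prenyl bromide (1-bromo-3-methylbut-2-ene)
Product: 12 methyl 7-methyl-3-oxooct-6-enoate, via acetoacetate dianion 11 (not isolated)
Conditions: NaH, THF, 0 °C; n-BuLi, 0 °C; 10, 0 °C → rt; aq. HCl
Reagents that add atoms: none
Why: In this acetoacetate dianion alkylation the more basic γ-carbanion should displace bromide from the primary allylic carbon by SN2, giving the γ-prenylated β-keto ester.

Step 6
Reactants: 12 methyl 7-methyl-3-oxooct-6-enoate
Product: 14 methyl (E)-3-methoxy-7-methylocta-2,6-dienoate, via dimethyl ketal 13 (not isolated)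
Conditions: HC(OMe)3, MeOH, cat. H2SO4, rt; then quinoline, distil at reduced pressure
Reagents that add atoms: trimethyl orthoformate, COC(OC)OC
Why: Acid-catalysed ketalisation of the ketone followed by loss of methanol toward the ester (O-methylation of a β-keto ester) should give the conjugated (E)-β-methoxy enoate, the trisubstituted alkene being inert to catalytic acid in methanol at room temperature.

Step 7
Reactants: 14 methyl (E)-3-methoxy-7-methylocta-2,6-dienoate
Product: 16 1,3-dimethoxy-7-methyl-1-(trimethylsilyloxy)octa-1,3,6-triene, via lithium dienolate 15 (not isolated)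
Conditions: LDA, THF, −78 °C; TMSCl, −78 °C → rt; pentane, filter, concentrate (used crude)
Reagents that add atoms: chlorotrimethylsilane, C[Si](C)(C)Cl
Why: Kinetic γ-deprotonation of the β-methoxy enoate at C4 (the only acidic site, syn to the ester) and O-silylation of the extended enolate should give the vinylketene acetal, with the side chain expected to lie anti to C2 across the new C3=C4 bond because the dienolate is born s-cis and an inward chain would clash with the ester terminus.

Step 8
Reactants: 8 (2S)-2-[4-methoxy-3-(methoxymethoxy)phenyl]-5-(phenylsulfinyl)-2,3-dihydro-4H-pyran-4-one; 16 1,3-dimethoxy-7-methyl-1-(trimethylsilyloxy)octa-1,3,6-triene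
Product: 20 (2S)-5-hydroxy-7-methoxy-2-[4-methoxy-3-(methoxymethoxy)phenyl]-8-(3-methylbut-2-en-1-yl)-2,3-dihydro-4H-chromen-4-one, via cycloadduct 17 (not isolated), via cyclohexadiene 18 (not isolated), via silyl ether 19 (not isolated)
Conditions: 16 (2.5 equiv), toluene, 0 °C → 80 °C; then aq. citric acid, THF, rt
Reagents that add atoms: none
Why: Proposed new method: the electron-rich vinylketene acetal 16 should add across the sulfinyl-activated C4a=C8a bond of 8 in a concerted but asynchronous [4+2] cycloaddition, in which the nucleophilic prenyl-bearing terminus (future C8) bonds first to the enone β-carbon C8a and the ketene acetal carbon (future C5) then closes onto the sulfinyl-bearing C4a, so that ring A is closed as a six-membered carbocycle by two new σ bonds. The closest known reaction type is the regiocontrolled Diels–Alder benzannulation of 1,1-dioxygenated 3-oxy dienes with halo- or sulfinyl-substituted quinones and cyclic enones; a 5-sulfinyl-2,3-dihydropyran-4-one has not been used as the dienophile. In adduct 17 the sulfinyl group and H-8a are cis by suprafacial addition and C5 carries no hydrogen, so thermal syn elimination of benzenesulfenic acid can only restore the C4a=C8a double bond, and 1,4-loss of methanol from C5 and C8 of 18 then aromatises ring A to silyl ether 19, which mild aqueous acid converts into the chelated 5-hydroxyl. No new stereocentre survives, and C2, which lies outside the reacting array, is carried through unchanged because the medium stays neutral and non-basic. The step needs regioselectivity (C8 to C8a), which the matched polarisation secures since the carbonyl and the sulfinyl group both direct the nucleophilic terminus to C8a, and it needs ring closure to outrun expulsion of O1 from a stepwise Michael intermediate, which a non-polar solvent and the absence of any Lewis acid should favour.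

Step 9
Reactants: 20 (2S)-5-hydroxy-7-methoxy-2-[4-methoxy-3-(methoxymethoxy)phenyl]-8-(3-methylbut-2-en-1-yl)-2,3-dihydro-4H-chromen-4-one
Product: 21 (2S)-5-hydroxy-2-(3-hydroxy-4-methoxyphenyl)-7-methoxy-8-(3-methylbut-2-en-1-yl)-2,3-dihydro-4H-chromen-4-one
Conditions: aq. HCl (3 M), MeOH, 40 °C
Reagents that add atoms: none
Why: Acid-catalysed acetal methanolysis should release the ring B phenol without epimerising C2 (flavanone ring opening is a base-driven process) and without touching the prenyl group, whose neighbours O1 and the 7-methoxyl offer no free hydroxyl for cyclisation.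

**Compound list** (Ar = 4-methoxy-3-(methoxymethoxy)phenyl)

1 | isovanillin (3-hydroxy-4-methoxybenzaldehyde) | COc1ccc(C=O)cc1O | starting material
2 | 4-methoxy-3-(methoxymethoxy)benzaldehyde | COCOc1cc(C=O)ccc1OC | intermediate
3 | (E)-1-methoxy-3-(trimethylsilyloxy)buta-1,3-diene | CO/C=C/C(=C)O[Si](C)(C)C | starting material
4 | (S,E)-5-Ar-1-methoxy-5-(trimethylsilyloxy)pent-1-en-3-one (not isolated) | CO/C=C/C(=O)C[C@H](O[Si](C)(C)C)c1ccc(OC)c(OCOC)c1 | intermediate
5 | (S)-2-Ar-2,3-dihydro-4H-pyran-4-one | O=C1C[C@@H](c2ccc(OC)c(OCOC)c2)OC=C1 | intermediate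
6 | (2S)-2-Ar-6-chloro-5-(phenylsulfanyl)tetrahydro-4H-pyran-4-one, C5 and C6 undefined (not isolated) | O=C1C[C@@H](c2ccc(OC)c(OCOC)c2)OC(Cl)C1Sc1ccccc1 | intermediate
7 | (S)-2-Ar-5-(phenylsulfanyl)-2,3-dihydro-4H-pyran-4-one | O=C1C[C@@H](c2ccc(OC)c(OCOC)c2)OC=C1Sc1ccccc1 | intermediate
8 | (2S)-2-Ar-5-(phenylsulfinyl)-2,3-dihydro-4H-pyran-4-one, both sulfur epimers | O=C1C[C@@H](c2ccc(OC)c(OCOC)c2)OC=C1S(=O)c1ccccc1 | intermediate
9 | methyl acetoacetate | COC(=O)CC(C)=O | starting material
10 | prenyl bromide (1-bromo-3-methylbut-2-ene) | CC(C)=CCBr | starting material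
11 | sodium lithium dianion of methyl acetoacetate (not isolated) | [Na+].[Li+].[CH2-]C(=O)[CH-]C(=O)OC | intermediate
12 | methyl 7-methyl-3-oxooct-6-enoate | COC(=O)CC(=O)CCC=C(C)C | intermediate
13 | methyl 3,3-dimethoxy-7-methyloct-6-enoate (not isolated) | COC(=O)CC(OC)(OC)CCC=C(C)C | intermediate
14 | methyl (E)-3-methoxy-7-methylocta-2,6-dienoate | COC(=O)/C=C(/OC)CCC=C(C)C | intermediate
15 | lithium dienolate of 14 (not isolated) | [Li+].COC([O-])=C/C(OC)=C/CC=C(C)C | intermediate
16 | 1,3-dimethoxy-7-methyl-1-(trimethylsilyloxy)octa-1,3,6-triene, side chain anti to C2 | COC(O[Si](C)(C)C)=C/C(OC)=C/CC=C(C)C | intermediate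
17 | (2S)-2-Ar-5,7-dimethoxy-8-(3-methylbut-2-en-1-yl)-4a-(phenylsulfinyl)-5-(trimethylsilyloxy)-2,3,4a,5,8,8a-hexahydro-4H-chromen-4-one, other centres undefined (not isolated) | COc1ccc([C@@H]2CC(=O)C3(S(=O)c4ccccc4)C(O2)C(CC=C(C)C)C(OC)=CC3(OC)O[Si](C)(C)C)cc1OCOC | intermediate
18 | (2S)-2-Ar-5,7-dimethoxy-8-(3-methylbut-2-en-1-yl)-5-(trimethylsilyloxy)-2,3,5,8-tetrahydro-4H-chromen-4-one, C5 and C8 undefined (not isolated) | COc1ccc([C@@H]2CC(=O)C3=C(O2)C(CC=C(C)C)C(OC)=CC3(OC)O[Si](C)(C)C)cc1OCOC | intermediate
19 | (2S)-2-Ar-7-methoxy-8-(3-methylbut-2-en-1-yl)-5-(trimethylsilyloxy)-2,3-dihydro-4H-chromen-4-one (not isolated) | COc1ccc([C@@H]2CC(=O)c3c(O[Si](C)(C)C)cc(OC)c(CC=C(C)C)c3O2)cc1OCOC | intermediate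
20 | (2S)-2-Ar-5-hydroxy-7-methoxy-8-(3-methylbut-2-en-1-yl)-2,3-dihydro-4H-chromen-4-one | COc1ccc([C@@H]2CC(=O)c3c(O)cc(OC)c(CC=C(C)C)c3O2)cc1OCOC | intermediate
21 | (2S)-5-hydroxy-2-(3-hydroxy-4-methoxyphenyl)-7-methoxy-8-(3-methylbut-2-en-1-yl)-2,3-dihydro-4H-chromen-4-one | COc1ccc([C@@H]2CC(=O)c3c(O)cc(OC)c(CC=C(C)C)c3O2)cc1O | target

**Totals**

Total step count: 9.
Longest linear sequence: 6 steps (steps 1, 2, 3, 4, 8, 9); the diene branch (steps 5, 6, 7) joins at step 8.

**The three steps most likely to fail**

1. Step 8 (new method). Possible failures: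
- Bond formation may become stepwise, and the Michael-type intermediate may then expel O1 from C8a, so that ring C opens and ring A never closes.
- The push–pull alkene may be too weakly electrophilic, so that the diene is lost to hydrolysis or silyl transfer first.
- Aromatisation may lose trimethylsilanol in place of methanol and leave a 5-methyl ether.

Fallback (known chemistry throughout; sets out from aldehyde 2 and prenyl bromide 10, returns at 20): commercial 2',6'-dihydroxy-4'-methoxyacetophenone is mono-O-prenylated with 10 (K2CO3, acetone, reflux; the second hydroxyl stays chelated to the carbonyl) to give 1-[2-hydroxy-4-methoxy-6-(3-methylbut-2-enyloxy)phenyl]ethanone F1. Claisen–Schmidt condensation of F1 with 2 (KOH, EtOH, rt) should give the 2'-hydroxychalcone F2, and oxa-Michael ring closure through its only free hydroxyl (NaOAc, EtOH, reflux) the racemic 5-O-prenyl flavanone F3. Preparative chromatography on a polysaccharide chiral stationary phase separates the (2S)-5-O-prenyl flavanone F4 from its (2R)-antipode F5, which can be returned to F3 by base-induced ring opening and reclosure. A para-Claisen–Cope rearrangement of F4, catalysed by Eu(fod)3 (fod = 6,6,7,7,8,8,8-heptafluoro-2,2-dimethyloctane-3,5-dionate) in CHCl3 at 60 °C, then moves the prenyl group from O5 through C6 to C8 and gives 20.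

2. Step 7. Possible failures:
- Deprotonation may give the C3=C4 isomer with the side chain turned inward, which cannot reach the reacting s-cis conformation.
- Silylation may occur on carbon.
- The ketene acetal may hydrolyse back to 14 during handling.

Fallback (sets out from sulfoxide 8, returns at 20; the prenyl group is no longer carried in the diene): commercial methyl (E)-3-methoxybut-2-enoate is converted (LDA, TMSCl, THF, −78 °C) into the unsubstituted 1,3-dimethoxy-1-(trimethylsilyloxy)buta-1,3-diene F6, which has no C4 geometry to control. Cycloaddition of F6 with 8 under the conditions of step 8 should give the 8-unsubstituted (2S)-5-hydroxy-7-methoxy flavanone methoxymethyl ether F7. Mitsunobu etherification of its 5-hydroxyl with 3-methylbut-2-en-1-ol (PPh3, DIAD, THF) gives the 5-O-prenyl ether F4 already described, and the same Eu(fod)3-catalysed Claisen–Cope rearrangement delivers 20.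

3. Step 3. Possible failures:
- The reaction may stall at the chloro adduct, which would hydrolyse on work-up with opening of ring C.
- The electron-rich ring B may be sulfenylated in competition.

Fallback (sets out from 5, returns at 7; halogenation and cross-coupling replace electrophilic sulfenylation): α-iodination of the vinylogous ester (I2, pyridine, CH2Cl2, rt) should give the (S)-5-iodo dihydropyranone F8, and Pd-catalysed C–S cross-coupling with thiophenol (Pd2(dba)3, Xantphos, iPr2NEt, dioxane, 90 °C) then gives sulfide 7.

**Further compounds**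

F1 | step 8 | 1-[2-hydroxy-4-methoxy-6-(3-methylbut-2-enyloxy)phenyl]ethanone | CC(=O)c1c(O)cc(OC)cc1OCC=C(C)C
F2 | step 8 | (E)-1-[2-hydroxy-4-methoxy-6-(3-methylbut-2-enyloxy)phenyl]-3-[4-methoxy-3-(methoxymethoxy)phenyl]prop-2-en-1-one | COCOc1cc(/C=C/C(=O)c2c(O)cc(OC)cc2OCC=C(C)C)ccc1OC
F3 | step 8 | racemic 7-methoxy-2-[4-methoxy-3-(methoxymethoxy)phenyl]-5-(3-methylbut-2-enyloxy)-2,3-dihydro-4H-chromen-4-one | COc1ccc(C2CC(=O)c3c(OCC=C(C)C)cc(OC)cc3O2)cc1OCOC
F4 | step 8 | (2S)-7-methoxy-2-[4-methoxy-3-(methoxymethoxy)phenyl]-5-(3-methylbut-2-enyloxy)-2,3-dihydro-4H-chromen-4-one | COc1ccc([C@@H]2CC(=O)c3c(OCC=C(C)C)cc(OC)cc3O2)cc1OCOC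
F5 | step 8 | (2R)-7-methoxy-2-[4-methoxy-3-(methoxymethoxy)phenyl]-5-(3-methylbut-2-enyloxy)-2,3-dihydro-4H-chromen-4-one | COc1ccc([C@H]2CC(=O)c3c(OCC=C(C)C)cc(OC)cc3O2)cc1OCOC
F6 | step 7 | 1,3-dimethoxy-1-(trimethylsilyloxy)buta-1,3-diene | COC(O[Si](C)(C)C)=CC(OC)=C
F7 | step 7 | (2S)-5-hydroxy-7-methoxy-2-[4-methoxy-3-(methoxymethoxy)phenyl]-2,3-dihydro-4H-chromen-4-one | COc1ccc([C@@H]2CC(=O)c3c(O)cc(OC)cc3O2)cc1OCOC
F8 | step 3 | (S)-5-iodo-2-[4-methoxy-3-(methoxymethoxy)phenyl]-2,3-dihydro-4H-pyran-4-one | O=C1C[C@@H](c2ccc(OC)c(OCOC)c2)OC=C1I
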